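Ring B of the target is a cyclohexane-1,4-diol: C6 and C9 both carry oxygen and are bridged on one side by C5–C10 of ring A and on the other by the propene unit C7–C8(–C17). The route therefore builds a ring A γ-keto aldehyde (formyl C6 on C5, ketone C9 on C10, side chain complete) and inserts an allyl group as a vicinal double donor in one flask. Allylboration of the aldehyde forms C6–C7; iron-hydride hydrogen atom transfer then turns the alkene into a C8 radical that closes onto the C9 ketone and sets C8 and C9. The C10 quaternary centre comes from an anionic oxy-Cope rearrangement of a β-cyclocitral homoaldol adduct.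

Key step: step 9

Remarks on the chemistry: labdane numbering (C1 to C20) is used for all intermediates. The configuration drawn at the oxygen-bearing C9 of 11, 12, 14 and 15 is the one expected from a chair transition state; it is of no consequence because C9 becomes a ketone in step 8. Compounds 1, 2, 4, 13 and 17 are taken as commercial.

Step 1
Reactants: 1 allyl alcohol; 2 N,N-diisopropylcarbamoyl chloride
Product: 3 allyl N,N-diisopropylcarbamate
Conditions: NaH, THF, 0 °C to reflux
Reagents that add atoms: none
Why: Carbamoylation of the alkoxide (acyl substitution) should give the carbamate needed as a homoenolate precursor.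

Step 2
Reactants: 3 allyl N,N-diisopropylcarbamate; 4 β-cyclocitral
Product: 7 racemic (Z)-4-hydroxy-4-(2,6,6-trimethylcyclohex-1-en-1-yl)but-1-en-1-yl N,N-diisopropylcarbamate, via lithiated carbamate 5 (not isolated), via allyltitanium reagent 6 (not isolated)
Conditions: s-BuLi, TMEDA, Et2O, −78 °C; ClTi(OiPr)3, −78 °C; then 4, −78 to −20 °C; aq. NH4Cl
Reagents that add atoms: none
Why: Hoppe homoaldol reaction: the α-lithiated carbamate is transmetalated to titanium and the allyltitanium should add to the aldehyde through its γ-carbon in a six-membered chair transition state, which gives the (Z)-enol carbamate (racemic at C6).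

Step 3
Reactants: 7 racemic homoaldol adduct
Product: 8 (Z)-4-oxo-4-(2,6,6-trimethylcyclohex-1-en-1-yl)but-1-en-1-yl N,N-diisopropylcarbamate
Conditions: Dess–Martin periodinane, NaHCO3, CH2Cl2, 0 °C
Reagents that add atoms: none
Why: Dess–Martin oxidation of the allylic alcohol under buffered conditions should leave the enol carbamate and the β,γ-alkene in place.

Step 4
Reactants: 8 ketone
Product: 9 (S,Z)-4-hydroxy-4-(2,6,6-trimethylcyclohex-1-en-1-yl)but-1-en-1-yl N,N-diisopropylcarbamate
Conditions: (R)-2-methyl-CBS-oxazaborolidine (cat.), catecholborane, toluene, −78 °C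
Reagents that add atoms: none
Why: Corey–Bakshi–Shibata reduction: the bulky trimethylcyclohexenyl group acts as the large substituent, so the (R)-oxazaborolidine should deliver hydride to give the (S)-carbinol needed for chirality transfer.

Step 5
Reactants: 9 (S)-carbinol
Product: 11 (1R)-1-[(1S,2S)-2-formyl-1,3,3-trimethylcyclohexyl]allyl N,N-diisopropylcarbamate (formyl trans to the side chain; 5α-H, 10β-methyl), via potassium enolate 10 (not isolated)
Conditions: KH, 18-crown-6, THF, 0 °C to rt; AcOH, −78 °C
Reagents that add atoms: none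
Why: Anionic oxy-Cope rearrangement ([3,3]-sigmatropic): allylic 1,3-strain against the C10 methyl should keep the carbinol hydrogen of 9 eclipsed with the ring double bond, so the enol carbamate terminus is delivered to the α face of C10 (10S), and the enolate should be protonated axially, anti to the syn-axial methyls on C4 and C10, which places the formyl group trans to the new side chain.

Step 6
Reactants: 11 aldehyde carbamate
Product: 12 (1R)-1-[(1S,2S)-2-(hydroxymethyl)-1,3,3-trimethylcyclohexyl]prop-2-en-1-ol
Conditions: LiAlH4, THF, 0 °C to reflux; aq. NaOH work-up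
Reagents that add atoms: none
Why: Hydride reduction: LiAlH4 should reduce the aldehyde (which fixes C5) and cleave the hindered carbamate in the same operation.

Step 7
Reactants: 12 diol; 13 3-bromofuran-2(5H)-one
Product: 15 3-{(3R)-3-hydroxy-3-[(1S,2S)-2-(hydroxymethyl)-1,3,3-trimethylcyclohexyl]propyl}furan-2(5H)-one, via B-alkyl-9-BBN borane 14 (not isolated)
Conditions: 9-BBN (excess), THF, rt; then 13, Pd(dppf)Cl2 (cat.), AsPh3, K3PO4, DMF–H2O, rt
Reagents that add atoms: none
Why: Hydroboration with 9-BBN should place boron on the terminal carbon (C12), and a B-alkyl Suzuki–Miyaura coupling of the α-haloenone type should join C12 to C13 of the butenolide.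

Step 8
Reactants: 15 diol
Product: 16 (1S,2S)-2,6,6-trimethyl-2-[3-(2-oxo-2,5-dihydrofuran-3-yl)propanoyl]cyclohexane-1-carbaldehyde
Conditions: (COCl)2, DMSO, CH2Cl2, −78 °C; Et3N, −78 to 0 °C
Reagents that add atoms: none
Why: Swern oxidation: both alcohols are activated before the base is added, which should avoid lactol formation and over-oxidation of the 1,4-diol to a lactone.

Step 9
Reactants: 16 γ-keto aldehyde; 17 allylboronic acid pinacol ester
Product: 19 (5S,8R,9R,10S)-6,9-dihydroxylabd-13-en-16,15-olide as a mixture of C6 epimers (8α-methyl, 9α-hydroxy, trans-decalin), via homoallylic alcohol 18 (not isolated)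
Conditions: 17, EtOH, 50 °C; then Fe(acac)3 (cat.), PhSiH3, EtOH, 60 °C, high dilution
Reagents that add atoms: none
Why: Allylboration through a closed six-membered transition state should add the allyl group only to the aldehyde of 16 (the hindered C9 ketone does not react with the boronate) and form C6–C7, giving 18 as a mixture at C6. The iron hydride formed from Fe(acac)3 and PhSiH3 should then transfer a hydrogen atom to the terminal alkene carbon (the future C17 methyl), and the secondary C8 radical adds to the C9 ketone; the alkoxy radical is reduced and protonated to the tertiary alcohol. The closest known reaction types are the allylboration of aldehydes and the iron-hydride-initiated radical cyclization of alkene-tethered ketones, run here in sequence in one flask as a formal [4+2] annulation of a γ-keto aldehyde with a vicinal double donor. Ring B closes in the 6-exo-trig mode onto the carbonyl carbon through a chair in which C5–C6 and C10–C9 are equatorial on ring A and the C10 methyl is axial (trans ring fusion). The C8 methyl should take the equatorial position to avoid the 1,3-diaxial contact with the C10 methyl (8α-methyl), and the carbonyl oxygen should sit pseudo-axial, anti to the C10 methyl, with the side chain pseudo-equatorial (9α-hydroxy); C6 is not controlled here and is corrected in steps 10 and 11. The step needs aldehyde-over-ketone selectivity, secured by the boronate, and ring closure faster than reduction of the radical or its addition to the butenolide, secured by the six-membered intramolecular closure at high dilution and by the preference of the iron hydride for the electron-rich terminal alkene.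

Step 10
Reactants: 19 diol (C6 epimers)
Product: 20 (5S,8R,9R,10S)-9-hydroxy-6-oxolabd-13-en-16,15-olide
Conditions: Dess–Martin periodinane, NaHCO3, CH2Cl2, rt
Reagents that add atoms: none
Why: Dess–Martin oxidation: both C6 epimers should converge on one ketone, while the tertiary C9 alcohol cannot be oxidised.

Step 11
Reactants: 20 6-ketone
Product: 21 (5S,6R,8R,9R,10S)-6,9-dihydroxylabd-13-en-16,15-olide (6β,9α-diol)
Conditions: NaBH4, CeCl3·7H2O, MeOH, −20 to 0 °C
Reagents that add atoms: none
Why: Luche-type 1,2-reduction: hydride should approach the 6-ketone from the α face, away from the syn-axial methyls on C4 and C10, giving the axial 6β-alcohol, while CeCl3 suppresses conjugate reduction of the butenolide.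

Step 12
Reactants: 21 6β,9α-diol
Product: 22 (5S,6R,8R,9R,10S)-6-acetoxy-9-hydroxylabd-13-en-16,15-olide (target)
Conditions: Ac2O, DMAP, pyridine, 40 °C
Reagents that add atoms: acetic anhydride, CC(=O)OC(C)=O
Why: DMAP-catalysed acylation should acetylate only the secondary 6β-hydroxyl, the tertiary 9α-hydroxyl being too hindered.

Compound list
1 | allyl alcohol | C=CCO | starting material
2 | N,N-diisopropylcarbamoyl chloride | CC(C)N(C(C)C)C(Cl)=O | starting material
3 | allyl N,N-diisopropylcarbamate | C=CCOC(=O)N(C(C)C)C(C)C | intermediate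
4 | β-cyclocitral (2,6,6-trimethylcyclohex-1-ene-1-carbaldehyde) | CC1=C(C=O)C(C)(C)CCC1 | starting material
5 | 1-lithioallyl N,N-diisopropylcarbamate (TMEDA complex) | [Li+].C=C[CH-]OC(=O)N(C(C)C)C(C)C | intermediate
6 | [1-(N,N-diisopropylcarbamoyloxy)allyl]Ti(OiPr)3 | CC(C)O[Ti](OC(C)C)(OC(C)C)C(C=C)OC(=O)N(C(C)C)C(C)C | intermediate
7 | racemic (Z)-4-hydroxy-4-(2,6,6-trimethylcyclohex-1-en-1-yl)but-1-en-1-yl N,N-diisopropylcarbamate | OC(C/C=C\OC(=O)N(C(C)C)C(C)C)C1=C(C)CCCC1(C)C | intermediate
8 | (Z)-4-oxo-4-(2,6,6-trimethylcyclohex-1-en-1-yl)but-1-en-1-yl N,N-diisopropylcarbamate | O=C(C/C=C\OC(=O)N(C(C)C)C(C)C)C1=C(C)CCCC1(C)C | intermediate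
9 | (S,Z)-4-hydroxy-4-(2,6,6-trimethylcyclohex-1-en-1-yl)but-1-en-1-yl N,N-diisopropylcarbamate | O[C@@H](C/C=C\OC(=O)N(C(C)C)C(C)C)C1=C(C)CCCC1(C)C | intermediate
10 | potassium enolate of 11 | C=C[C@@H](OC(=O)N(C(C)C)C(C)C)[C@@]1(C)CCCC(C)(C)C1=C[O-].[K+] | intermediate
11 | (1R)-1-[(1S,2S)-2-formyl-1,3,3-trimethylcyclohexyl]allyl N,N-diisopropylcarbamate | C=C[C@@H](OC(=O)N(C(C)C)C(C)C)[C@@]1(C)CCCC(C)(C)[C@@H]1C=O | intermediate
12 | (1R)-1-[(1S,2S)-2-(hydroxymethyl)-1,3,3-trimethylcyclohexyl]prop-2-en-1-ol | C=C[C@@H](O)[C@@]1(C)CCCC(C)(C)[C@@H]1CO | intermediate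
13 | 3-bromofuran-2(5H)-one | O=C1OCC=C1Br | starting material
14 | B-alkyl-9-BBN borane of 12 (boron on the terminal carbon) | C1CCC2CCCC1B2CC[C@@H](O)[C@@]1(C)CCCC(C)(C)[C@@H]1CO | intermediate
15 | 3-{(3R)-3-hydroxy-3-[(1S,2S)-2-(hydroxymethyl)-1,3,3-trimethylcyclohexyl]propyl}furan-2(5H)-one | O=C1OCC=C1CC[C@@H](O)[C@@]1(C)CCCC(C)(C)[C@@H]1CO | intermediate
16 | (1S,2S)-2,6,6-trimethyl-2-[3-(2-oxo-2,5-dihydrofuran-3-yl)propanoyl]cyclohexane-1-carbaldehyde | O=C1OCC=C1CCC(=O)[C@@]1(C)CCCC(C)(C)[C@@H]1C=O | intermediate
17 | allylboronic acid pinacol ester | C=CCB1OC(C)(C)C(C)(C)O1 | starting material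
18 | 3-{3-[(1S,2S)-2-(1-hydroxybut-3-en-1-yl)-1,3,3-trimethylcyclohexyl]-3-oxopropyl}furan-2(5H)-one (both carbinol epimers) | O=C1OCC=C1CCC(=O)[C@@]1(C)CCCC(C)(C)[C@@H]1C(O)CC=C | intermediate
19 | (5S,8R,9R,10S)-6,9-dihydroxylabd-13-en-16,15-olide (C6 epimers) | OC1C[C@@H](C)[C@](O)(CCC2=CCOC2=O)[C@@]2(C)CCCC(C)(C)[C@H]12 | intermediate
20 | (5S,8R,9R,10S)-9-hydroxy-6-oxolabd-13-en-16,15-olide | O=C1C[C@@H](C)[C@](O)(CCC2=CCOC2=O)[C@@]2(C)CCCC(C)(C)[C@H]12 | intermediate
21 | (5S,6R,8R,9R,10S)-6,9-dihydroxylabd-13-en-16,15-olide | O[C@@H]1C[C@@H](C)[C@](O)(CCC2=CCOC2=O)[C@@]2(C)CCCC(C)(C)[C@H]12 | intermediate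
22 | (5S,6R,8R,9R,10S)-6-acetoxy-9-hydroxylabd-13-en-16,15-olide | CC(=O)O[C@@H]1C[C@@H](C)[C@](O)(CCC2=CCOC2=O)[C@@]2(C)CCCC(C)(C)[C@H]12 | target

Total step count: 12. Longest linear sequence: 12 steps (1 to 22).

Steps most likely to fail

Step 9. The C8 radical may be reduced by a second hydrogen atom transfer before it closes onto the hindered ketone, the alkoxy radical may fragment, or closure may place the oxygen equatorial. The fallback closes ring B by polar addition and sets C8 afterwards. It sets out from 16: indium-mediated Barbier allylation with 2,3-dibromopropene (In, THF–H2O) should give the 2-bromoallyl carbinol F1. An intramolecular Nozaki–Hiyama–Kishi addition of the alkenyl bromide to the C9 ketone (CrCl2, NiCl2 cat., DMF) should then give the exocyclic methylene diol F2. Hydrogen-atom-transfer hydrogenation (Mn(dpm)3, PhSiH3, t-BuOOH, i-PrOH) should deliver the thermodynamically preferred equatorial C8 methyl. The fallback comes back to the route at 19.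

Step 5. The potassium alkoxide may fragment by retro-homoaldol cleavage or pass its carbamoyl group to oxygen before it rearranges, and chirality transfer erodes if the oxido group takes the inside position. The fallback carries no oxygen through the rearrangement and adds the C9 oxygen afterwards; it still relies on chirality transfer from C6. It sets out from 4: Brown allylation with (−)-Ipc2B(allyl) should give (S)-1-(2,6,6-trimethylcyclohex-1-en-1-yl)but-3-en-1-ol F3. Anionic oxy-Cope rearrangement (KH, 18-crown-6, THF) should give trans-2-allyl-2,6,6-trimethylcyclohexane-1-carbaldehyde F4, and NaBH4 the primary alcohol F5. Allylic oxidation of the terminal allyl group (SeO2, t-BuOOH, CH2Cl2) should then give 12 together with its C9 epimer F6, which converges with 12 at 16. The fallback comes back to the route at 12.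

Step 7. The alkylborane may undergo protodeboronation or β-hydride elimination on palladium, and the bromobutenolide may decompose under the aqueous base. The fallback builds the butenolide by conjugate addition and sulfoxide elimination. It sets out from 12: Swern oxidation should give the vinyl ketone aldehyde F7. Michael addition of 3-(phenylthio)dihydrofuran-2(3H)-one (cat. DBU, THF) should give the adduct F8. Oxidation with mCPBA at −78 °C should give the sulfoxide F9, and thermal syn-elimination (toluene, 110 °C) should form the endocyclic butenolide. The fallback comes back to the route at 16.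

Further compounds
F1 | step 9 | 3-{3-[(1S,2S)-2-(3-bromo-1-hydroxybut-3-en-1-yl)-1,3,3-trimethylcyclohexyl]-3-oxopropyl}furan-2(5H)-one (both carbinol epimers) | O=C1OCC=C1CCC(=O)[C@@]1(C)CCCC(C)(C)[C@@H]1C(O)CC(Br)=C
F2 | step 9 | (5S,9R,10S)-6,9-dihydroxylabda-8(17),13-dien-16,15-olide (C6 epimers) | OC1CC(=C)[C@](O)(CCC2=CCOC2=O)[C@@]2(C)CCCC(C)(C)[C@H]12
F3 | step 5 | (S)-1-(2,6,6-trimethylcyclohex-1-en-1-yl)but-3-en-1-ol | O[C@@H](CC=C)C1=C(C)CCCC1(C)C
F4 | step 5 | trans-2-allyl-2,6,6-trimethylcyclohexane-1-carbaldehyde (formyl trans to allyl; 5α-H, 10β-methyl) | C=CC[C@@]1(C)CCCC(C)(C)[C@@H]1C=O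
F5 | step 5 | [trans-2-allyl-2,6,6-trimethylcyclohexyl]methanol (same configuration as F4) | C=CC[C@@]1(C)CCCC(C)(C)[C@@H]1CO
F6 | step 5 | (1S)-1-[(1S,2S)-2-(hydroxymethyl)-1,3,3-trimethylcyclohexyl]prop-2-en-1-ol (C9 epimer of 12) | C=C[C@H](O)[C@@]1(C)CCCC(C)(C)[C@@H]1CO
F7 | step 7 | (1S,2S)-2-acryloyl-2,6,6-trimethylcyclohexane-1-carbaldehyde | C=CC(=O)[C@@]1(C)CCCC(C)(C)[C@@H]1C=O
F8 | step 7 | (1S,2S)-2,6,6-trimethyl-2-{3-[2-oxo-3-(phenylthio)tetrahydrofuran-3-yl]propanoyl}cyclohexane-1-carbaldehyde (both epimers at the sulfur-bearing carbon) | O=C1OCCC1(Sc1ccccc1)CCC(=O)[C@@]1(C)CCCC(C)(C)[C@@H]1C=O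
F9 | step 7 | (1S,2S)-2,6,6-trimethyl-2-{3-[2-oxo-3-(phenylsulfinyl)tetrahydrofuran-3-yl]propanoyl}cyclohexane-1-carbaldehyde | O=C1OCCC1(S(=O)c1ccccc1)CCC(=O)[C@@]1(C)CCCC(C)(C)[C@@H]1C=O
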